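**Retrosynthetic overview**

1. The diketone is cut at its C(=O)–C(=O) bond. The benzil should arise by carbene-catalysed O→C transfer of a 4-methoxybenzoyl group from O7 to the formyl carbon on C6, which leads back to 7-hydroxy-5-methoxy-2,2-dimethyl-2H-chromene-6-carbaldehyde and 4-methoxybenzoyl chloride.
2. The pyran ring is cut at C3–C4 and O1–C2, giving 4,6-dihydroxy-2-methoxybenzene-1,3-dicarbaldehyde, 2-methylprop-1-enylboronic acid and a secondary amine (borono-Mannich condensation, then oxa-6π closure).
3. Feature: C5–OMe lies between C4a and C6, the two ring carbons that carry carbon substituents (C4 of the pyran ring and the diketone carbon), and each of these has an oxygen-bearing carbon on its far side (C8a–O1 and C7–OH). When C4 and the acyl carbon are both read as CHO, the benzene ring has a mirror plane through C5–OMe and C8–H, so the two formyl groups are equivalent and the annulation cannot give a regioisomer.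
4. The dialdehyde goes back to phloroglucinol: double Vilsmeier formylation, MOM protection of the two outer hydroxyls, methylation of the hydroxyl between the formyl groups, MOM removal.
5. Ring order: both benzene rings are bought; the pyran ring is the only ring formed (step 5).

Key step: step 5

Remark: the target has no stereogenic element (C2 carries two methyl groups), so the stereodescriptor-free SMILES is the full structure and no stereocontrol is needed. Locants are those of the 2H-chromene (O1, C2, C3, C4, C4a, C5–C8, C8a).

**Route**

Step 1
Reactants: 1 phloroglucinol (benzene-1,3,5-triol)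
Product: 3 2,4,6-trihydroxybenzene-1,3-dicarbaldehyde (2,4-diformylphloroglucinol), via bis(dimethyliminium) dichloride 2 (not isolated)
Conditions: POCl3 (2.5 equiv), DMF (2.5 equiv), 1,4-dioxane, 0 °C → rt; then H2O, rt
Reagents that add atoms: N,N-dimethylformamide CN(C)C=O; water O
Why: Vilsmeier–Haack formylation: phloroglucinol is nucleophilic enough to take up two chloroiminium electrophiles, the third substitution is slowed by the two iminium groups already on the ring, and aqueous hydrolysis of 2 releases both formyl groups.

Step 2
Reactants: 3 2,4,6-trihydroxybenzene-1,3-dicarbaldehyde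
Product: 4 2-hydroxy-4,6-bis(methoxymethoxy)benzene-1,3-dicarbaldehyde
Conditions: MOMCl (2.1 equiv), iPr2NEt (2.5 equiv), THF, 0 °C → rt
Reagents that add atoms: chloromethyl methyl ether COCCl
Why: Selective O-alkylation (MOM ether formation): the two outer hydroxyls, each flanked by one formyl group and a ring C–H, should react before the central hydroxyl, which is wedged between two formyl groups and held in a strong O–H···O=C hydrogen bond, so two equivalents of MOMCl should stop at the bis-ether.

Step 3
Reactants: 4 2-hydroxy-4,6-bis(methoxymethoxy)benzene-1,3-dicarbaldehyde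
Product: 5 2-methoxy-4,6-bis(methoxymethoxy)benzene-1,3-dicarbaldehyde
Conditions: MeI (3 equiv), K2CO3, DMF, 40 °C
Reagents that add atoms: iodomethane CI
Why: Williamson ether synthesis: with the other hydroxyls masked, the hindered chelated phenol is the only acidic site and should be methylated by excess MeI in a polar aprotic solvent, conditions that leave MOM ethers and formyl groups untouched.

Step 4
Reactants: 5 2-methoxy-4,6-bis(methoxymethoxy)benzene-1,3-dicarbaldehyde
Product: 6 4,6-dihydroxy-2-methoxybenzene-1,3-dicarbaldehyde
Conditions: 2 M aq. HCl, THF, 50 °C
Reagents that add atoms: none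
Why: Acid-catalysed hydrolysis of the MOM acetals, assisted by the neighbouring formyl groups, should free both phenols while the aryl methyl ether and the aldehydes are stable to dilute acid.

Step 5
Reactants: 6 4,6-dihydroxy-2-methoxybenzene-1,3-dicarbaldehyde; 7 2-methylprop-1-enylboronic acid
Product: 10 7-hydroxy-5-methoxy-2,2-dimethyl-2H-chromene-6-carbaldehyde, via Petasis allylic amine adduct 8 (not isolated), via vinyl ortho-quinone methide 9 (not isolated)
Conditions: Bn2NH (40 mol %), 1,4-dioxane, 90 °C; 7 (0.95 equiv) added slowly
Reagents that add atoms: none
Why: The secondary amine condenses with one formyl group to an iminium ion while the neighbouring phenol binds the boronic acid as a boronate, from which the 2-methylprop-1-enyl group is delivered intramolecularly to the iminium carbon (Petasis borono-Mannich reaction, C3–C4 bond), giving allylic amine 8. At 90 °C 8 should lose the amine, helped by the ortho and para oxygen donors, to give vinyl ortho-quinone methide 9, whose 1-oxatriene (O=C8a–C4a=C4–C3=C2) closes the pyran ring by thermal disrotatory oxa-6π electrocyclisation (O1–C2 bond) with rearomatisation. This is the known amine-promoted condensation of salicylaldehydes with alkenylboronic acids to 2H-chromenes, and 9 is the same type of intermediate as in phenol–enal chromene syntheses. No stereocentre is created, since C2 carries two methyl groups and the amine-bearing carbon of 8 becomes sp2. Regiochemistry needs no control, because the two formyl groups of 6 are related by the mirror plane through C2–OMe and C5–H of the benzene ring and each lies between the OMe and one OH, so either one gives 10. The selectivity required is mono- over double annulation; it should be secured by keeping 7 below one equivalent, by the statistical factor of two, and by the lower electrophilicity of the formyl group of 10, which has lost its electron-withdrawing meta-formyl partner.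

Step 6
Reactants: 10 7-hydroxy-5-methoxy-2,2-dimethyl-2H-chromene-6-carbaldehyde; 11 4-methoxybenzoyl chloride
Product: 12 6-formyl-5-methoxy-2,2-dimethyl-2H-chromen-7-yl 4-methoxybenzoate
Conditions: Et3N (1.5 equiv), DMAP (10 mol %), CH2Cl2, 0 °C → rt
Reagents that add atoms: none
Why: DMAP-catalysed O-acylation of the only hydroxyl of 10 with an acid chloride; the chromene alkene and the formyl group are inert to these conditions.

Step 7
Reactants: 12 6-formyl-5-methoxy-2,2-dimethyl-2H-chromen-7-yl 4-methoxybenzoate
Product: 13 1-(7-hydroxy-5-methoxy-2,2-dimethyl-2H-chromen-6-yl)-2-(4-methoxyphenyl)ethane-1,2-dione (target)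
Conditions: 2-(pentafluorophenyl)-6,7-dihydro-5H-pyrrolo[2,1-c][1,2,4]triazol-2-ium tetrafluoroborate (20 mol %), DBU (20 mol %), THF, 4 Å MS, 40 °C
Reagents that add atoms: none
Why: Proposed new method: the carbene should add to the formyl group to give an enaminol acyl-anion equivalent that attacks the neighbouring aryl ester carbonyl through a five-membered transition state, and collapse of the tetrahedral adduct should expel the phenoxide and then the catalyst, giving the 1,2-diketone with the 7-OH restored (an isomerisation driven by C–C bond formation and the chelated phenol ketone); the closest known reaction type is the carbene-catalysed intramolecular crossed benzoin reaction of an aldehyde with a ketone, here extended to an activated aryl ester as the acceptor.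

**Compound list**

1 | phloroglucinol (benzene-1,3,5-triol) | Oc1cc(O)cc(O)c1 | starting material
2 | bis(dimethyliminium) dichloride of 2,4-diformylphloroglucinol | C[N+](C)=Cc1c(O)cc(O)c(C=[N+](C)C)c1O.[Cl-].[Cl-] | intermediate
3 | 2,4,6-trihydroxybenzene-1,3-dicarbaldehyde | O=Cc1c(O)cc(O)c(C=O)c1O | intermediate
4 | 2-hydroxy-4,6-bis(methoxymethoxy)benzene-1,3-dicarbaldehyde | COCOc1cc(OCOC)c(C=O)c(O)c1C=O | intermediate
5 | 2-methoxy-4,6-bis(methoxymethoxy)benzene-1,3-dicarbaldehyde | COCOc1cc(OCOC)c(C=O)c(OC)c1C=O | intermediate
6 | 4,6-dihydroxy-2-methoxybenzene-1,3-dicarbaldehyde | COc1c(C=O)c(O)cc(O)c1C=O | intermediate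
7 | 2-methylprop-1-enylboronic acid | CC(C)=CB(O)O | starting material
8 | 3-[1-(dibenzylamino)-3-methylbut-2-en-1-yl]-4,6-dihydroxy-2-methoxybenzaldehyde (racemic) | COc1c(C=O)c(O)cc(O)c1C(C=C(C)C)N(Cc1ccccc1)Cc1ccccc1 | intermediate
9 | (3Z)-6-hydroxy-2-methoxy-3-(3-methylbut-2-en-1-ylidene)-4-oxocyclohexa-1,5-diene-1-carbaldehyde | O=C1C=C(O)C(C=O)=C(OC)/C1=C/C=C(C)C | intermediate
10 | 7-hydroxy-5-methoxy-2,2-dimethyl-2H-chromene-6-carbaldehyde | COc1c(C=O)c(O)cc2OC(C)(C)C=Cc12 | intermediate
11 | 4-methoxybenzoyl chloride | COc1ccc(cc1)C(Cl)=O | starting material
12 | 6-formyl-5-methoxy-2,2-dimethyl-2H-chromen-7-yl 4-methoxybenzoate | COc1ccc(cc1)C(=O)Oc1cc2OC(C)(C)C=Cc2c(OC)c1C=O | intermediate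
13 | 1-(7-hydroxy-5-methoxy-2,2-dimethyl-2H-chromen-6-yl)-2-(4-methoxyphenyl)ethane-1,2-dione | COc1ccc(C(=O)C(=O)c2c(O)cc3c(c2OC)C=CC(C)(C)O3)cc1 | target

**Step count and risks**

Total step count: 7. Longest linear sequence: 7 steps (1 → 13); 7 and 11 are bought.

Steps most likely to fail:

Step 7 (labelled step). The carbene may fail to add to the formyl group, which is flanked by two ortho substituents, or it may attack the aryl ester as an acyl-transfer nucleophile, so that the ester is cleaved and no C–C bond forms. The fallback uses known chemistry and sets out from aldehyde 10. Addition of 4-methoxybenzylmagnesium chloride (3 equiv, THF, 0 °C; one equivalent is consumed by the phenol) should give racemic 6-[1-hydroxy-2-(4-methoxyphenyl)ethyl]-5-methoxy-2,2-dimethyl-2H-chromen-7-ol F1. Oxidation of the benzylic alcohol (activated MnO2, CH2Cl2) should give the deoxybenzoin 1-(7-hydroxy-5-methoxy-2,2-dimethyl-2H-chromen-6-yl)-2-(4-methoxyphenyl)ethan-1-one F2. Riley oxidation of the activated methylene (SeO2, dioxane–H2O, reflux) then comes back to the route at 13; the chromene has no allylic C–H (C2 is quaternary) and should survive.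

Step 5 (key step). Iminium formation at a formyl group with two ortho substituents on an electron-rich ring may be slow, and the second salicylaldehyde unit of 10 may be annulated as well, giving over-reaction to a bis-pyran. The fallback replaces the catalytic three-component condensation by a stoichiometric organometallic addition and sets out from the protected dialdehyde 5. One equivalent of 2-methylprop-1-enylmagnesium bromide (THF, −78 °C) should give the racemic mono-adduct 3-(1-hydroxy-3-methylbut-2-en-1-yl)-2-methoxy-4,6-bis(methoxymethoxy)benzaldehyde F3, with unreacted 5 recycled. Treatment with aq. HCl in THF at 50 °C should remove both MOM groups and ionise the allylic alcohol to the same ortho-quinone methide, which closes to the chromene and comes back to the route at 10.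

Step 2. Etherification may be poorly site-selective among the three phenols, or may run on to the tris-ether. The fallback sets the regiochemistry with a blocking group instead of selective protection and sets out from phloroglucinol 1. Kolbe–Schmitt carboxylation (KHCO3, H2O, CO2, 50 °C) should give 2,4,6-trihydroxybenzoic acid F4. Esterification and methylation of the para hydroxyl in one operation (MeI, 2 equiv, KHCO3 then K2CO3, DMF) should give methyl 2,6-dihydroxy-4-methoxybenzoate F5. Double Duff formylation (hexamethylenetetramine, TFA, reflux; then aq. HCl) at the only two free ring positions should give methyl 3,5-diformyl-2,6-dihydroxy-4-methoxybenzoate F6. Saponification (aq. NaOH, heat) and decarboxylation on acidification and warming come back to the route at 6.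

Further compounds
F1 | step 7 | 6-[1-hydroxy-2-(4-methoxyphenyl)ethyl]-5-methoxy-2,2-dimethyl-2H-chromen-7-ol (racemic) | COc1ccc(CC(O)c2c(O)cc3OC(C)(C)C=Cc3c2OC)cc1
F2 | step 7 | 1-(7-hydroxy-5-methoxy-2,2-dimethyl-2H-chromen-6-yl)-2-(4-methoxyphenyl)ethan-1-one | COc1ccc(CC(=O)c2c(O)cc3OC(C)(C)C=Cc3c2OC)cc1
F3 | step 5 | 3-(1-hydroxy-3-methylbut-2-en-1-yl)-2-methoxy-4,6-bis(methoxymethoxy)benzaldehyde (racemic) | COCOc1cc(OCOC)c(C(O)C=C(C)C)c(OC)c1C=O
F4 | step 2 | 2,4,6-trihydroxybenzoic acid | OC(=O)c1c(O)cc(O)cc1O
F5 | step 2 | methyl 2,6-dihydroxy-4-methoxybenzoate | COC(=O)c1c(O)cc(OC)cc1O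
F6 | step 2 | methyl 3,5-diformyl-2,6-dihydroxy-4-methoxybenzoate | COC(=O)c1c(O)c(C=O)c(OC)c(C=O)c1O
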